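**Plan**

- Retrosynthesis: the three C–Br bonds of ring A are cut first (bromination of a free phenol), then the benzyl ether on the central oxygen. Ring B is then cut across C1'–C2' and C5'–C6'.
- Enabling feature: the bromines at C2' and C4' of ring B map onto C3 and C5 of 3,5-dibromo-2-pyrone. C1' and C6' are the two carbons of an ethynyl ether whose oxygen is already the diaryl ether oxygen.
- Forward: ring A comes intact from o-vanillin (benzylation, Dakin oxidation). The new phenol oxygen is turned into an ethynyl ether with trichloroethylene and n-BuLi.
- Ring B is then built on that oxygen by pyrone Diels–Alder reaction and loss of CO2. Debenzylation and tribromination of ring A finish the synthesis.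
- Stereochemistry: the target has no stereocentre and no stereogenic double bond. The E geometry of the dichlorovinyl ether and the bridgeheads of the cycloadduct are transient.

Key step: step 6

**Route**

Step 1
Reactants: 1 o-vanillin (2-hydroxy-3-methoxybenzaldehyde)
Product: 2 2-(benzyloxy)-3-methoxybenzaldehyde
Conditions: BnBr, K2CO3, DMF, 60 °C
Reagents that add atoms: benzyl bromide, SMILES BrCc1ccccc1
Why: Williamson ether synthesis; the phenoxide formed with K2CO3 in DMF displaces bromide from the benzylic halide by SN2, and the aldehyde is inert to these conditions.

Step 2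
Reactants: 2 2-(benzyloxy)-3-methoxybenzaldehyde
Product: 4 2-(benzyloxy)-3-methoxyphenol, via aryl formate 3 (not isolated)
Conditions: mCPBA, CH2Cl2, 0 °C to rt; then cat. K2CO3, MeOH, rt
Reagents that add atoms: mCPBA (3-chloroperoxybenzoic acid), SMILES OOC(=O)c1cccc(Cl)c1
Why: Baeyer–Villiger (Dakin-type) oxidation; the electron-rich, ortho-alkoxylated aryl group migrates in preference to hydrogen in the Criegee intermediate, and the resulting formate is removed by base-catalysed transesterification with methanol.

Step 3
Reactants: 4 2-(benzyloxy)-3-methoxyphenol; 5 trichloroethylene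
Product: 7 (E)-2-(benzyloxy)-1-[(1,2-dichloroethenyl)oxy]-3-methoxybenzene, via dichloroacetylene 6 (not isolated)
Conditions: 5 (excess), K2CO3, DMF, 70 °C
Reagents that add atoms: none
Why: Elimination–addition known for phenols and trichloroethylene; base removes HCl to give dichloroacetylene, to which the phenoxide adds anti, which sets the E geometry (of no consequence later).

Step 4
Reactants: 7 (E)-2-(benzyloxy)-1-[(1,2-dichloroethenyl)oxy]-3-methoxybenzene
Product: 10 2-(benzyloxy)-1-(ethynyloxy)-3-methoxybenzene, via chloroalkynyl ether 8 (not isolated), via lithium acetylide 9 (not isolated)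
Conditions: n-BuLi (2.3 equiv), THF, −78 to −40 °C; then H2O, −78 °C; cold non-acidic work-up, used at once as a toluene solution
Reagents that add atoms: none
Why: Established dichlorovinyl ether to ynol ether conversion; n-BuLi removes the vinylic hydrogen and LiCl is lost by beta-elimination, a second equivalent performs chlorine–lithium exchange on the chloroalkyne, and the acetylide is protonated cold, at a temperature where benzylic or ring lithiation of the ether groups should not compete.

Step 5
Reactants: 11 coumalic acid (2-oxo-2H-pyran-5-carboxylic acid)
Product: 12 3,5-dibromo-2H-pyran-2-one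
Conditions: NBS (2.5 equiv), cat. Bu4NBr, CHCl3, 50 °C
Reagents that add atoms: N-bromosuccinimide, SMILES O=C1CCC(=O)N1Br
Why: Bromodecarboxylation; electrophilic bromine attacks C5 ipso to the carboxyl group with loss of CO2, and a second equivalent brominates the enol-ether-like C3 of the pyrone.

Step 6
Reactants: 10 2-(benzyloxy)-1-(ethynyloxy)-3-methoxybenzene; 12 3,5-dibromo-2H-pyran-2-one
Product: 14 2-(benzyloxy)-1-(2,4-dibromophenoxy)-3-methoxybenzene, via bridged lactone 13 (not isolated)
Conditions: 12 (2 equiv), toluene, 110 °C, slow addition of 10, cat. BHT, N2
Reagents that add atoms: none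
Why: The low-lying LUMO of the electron-poor pyrone 12 and the HOMO of the ynol ether 10 combine in an inverse-electron-demand, concerted but asynchronous [4+2] cycloaddition in which the terminal alkyne carbon bonds ahead to the electrophilic C6 of the pyrone and the oxygen-bearing carbon bonds to C3, giving the bridged lactone 13. A thermally allowed retro-[4+2] step then expels CO2 from 13 and leaves the aromatic ring B. The closest known reaction type is the Diels–Alder/decarboxylation benzannulation of 2-pyrones with alkynes, together with the inverse-demand cycloadditions of 3,5-dibromo-2-pyrone with enol ethers. Ring B closes as a six-membered carbocycle by intermolecular cycloaddition (C1'–C2' and C5'–C6' made in one operation) and is aromatised by the cycloreversion; no stereocentre is created in 14, because the two bridgehead centres of 13 vanish with the CO2 bridge. The step needs regioselectivity (2,4-dibromo, not 3,5-dibromo, ring B), and the substrates secure it by matched polarisation: the beta carbon of the ynol ether is its nucleophilic end and C6 of the pyrone its most electrophilic end, while the developing charges are stabilised by the ether oxygen on one partner and by the lactone carbonyl and the C3 bromine on the other. Chemoselectivity against self-condensation of the labile ynol ether is served by adding it slowly to an excess of the cheap pyrone.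

Step 7
Reactants: 14 2-(benzyloxy)-1-(2,4-dibromophenoxy)-3-methoxybenzene
Product: 15 2-(2,4-dibromophenoxy)-6-methoxyphenol
Conditions: BCl3 (2 equiv), C6HMe5 (3 equiv), CH2Cl2, −78 °C; then H2O
Reagents that add atoms: none
Why: Lewis-acid ether cleavage; BCl3 ionises the benzyl ether selectively at low temperature and pentamethylbenzene traps the benzyl cation by Friedel–Crafts alkylation, which spares the methyl ether, the diaryl ether and the aryl bromides that hydrogenolysis would endanger.

Step 8
Reactants: 15 2-(2,4-dibromophenoxy)-6-methoxyphenol
Product: 16 3,4,5-tribromo-2-(2,4-dibromophenoxy)-6-methoxyphenol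
Conditions: Br2 (3.3 equiv), AcOH, rt to 50 °C
Reagents that add atoms: bromine, SMILES BrBr
Why: Electrophilic aromatic bromination; each free position of ring A is para to an oxygen donor (C4 to OH, C3 to OMe, C5 to the aryloxy group), so all three should be taken, while ring B carries two deactivating bromines and a single donor and should stay untouched.

**Compound list**

1 | o-vanillin (2-hydroxy-3-methoxybenzaldehyde) | COc1cccc(C=O)c1O | starting material
2 | 2-(benzyloxy)-3-methoxybenzaldehyde | COc1cccc(C=O)c1OCc1ccccc1 | intermediate
3 | 2-(benzyloxy)-3-methoxyphenyl formate (not isolated) | COc1cccc(OC=O)c1OCc1ccccc1 | intermediate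
4 | 2-(benzyloxy)-3-methoxyphenol | COc1cccc(O)c1OCc1ccccc1 | intermediate
5 | trichloroethylene | ClC=C(Cl)Cl | starting material
6 | dichloroacetylene (not isolated) | ClC#CCl | intermediate
7 | (E)-2-(benzyloxy)-1-[(1,2-dichloroethenyl)oxy]-3-methoxybenzene | COc1cccc(O/C(Cl)=C\Cl)c1OCc1ccccc1 | intermediate
8 | 2-(benzyloxy)-1-[(chloroethynyl)oxy]-3-methoxybenzene (not isolated) | COc1cccc(OC#CCl)c1OCc1ccccc1 | intermediate
9 | lithium [2-(benzyloxy)-3-methoxyphenoxy]ethynide (not isolated) | [Li]C#COc1cccc(OC)c1OCc1ccccc1 | intermediate
10 | 2-(benzyloxy)-1-(ethynyloxy)-3-methoxybenzene | COc1cccc(OC#C)c1OCc1ccccc1 | intermediate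
11 | coumalic acid (2-oxo-2H-pyran-5-carboxylic acid) | O=C(O)c1ccc(=O)oc1 | starting material
12 | 3,5-dibromo-2H-pyran-2-one | O=c1occ(Br)cc1Br | intermediate
13 | 5-[2-(benzyloxy)-3-methoxyphenoxy]-4,7-dibromo-2-oxabicyclo[2.2.2]octa-5,7-dien-3-one (racemic, bridgehead configuration fixed by the bicycle, not isolated) | O=C1OC2C=C(Oc3cccc(OC)c3OCc3ccccc3)C1(Br)C=C2Br | intermediate
14 | 2-(benzyloxy)-1-(2,4-dibromophenoxy)-3-methoxybenzene | COc1cccc(Oc2ccc(Br)cc2Br)c1OCc1ccccc1 | intermediate
15 | 2-(2,4-dibromophenoxy)-6-methoxyphenol | COc1cccc(Oc2ccc(Br)cc2Br)c1O | intermediate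
16 | 3,4,5-tribromo-2-(2,4-dibromophenoxy)-6-methoxyphenol | COc1c(O)c(Oc2ccc(Br)cc2Br)c(Br)c(Br)c1Br | target

**Step count**

Total steps: 8. Longest linear sequence: 7 steps (steps 1, 2, 3, 4, 6, 7, 8 from o-vanillin); step 5 is a one-step side branch.

**Steps most likely to fail, with fallbacks**

Step 6. The terminal ynol ether may oligomerise or be hydrated by adventitious acid faster than it cycloadds at the temperature the alkyne needs. The cycloaddition could also lose part of its regiocontrol. The fallback gives up the cycloaddition and attaches ring B as a preformed unit. It sets out from phenol 4. Bis(2,4-dibromophenyl)iodonium chloride F1 is prepared from 1,3-dibromobenzene and iodyl sulfate in H2SO4 and precipitated with NaCl. It is heated with 4 and NaOH in water/dioxane. Metal-free O-arylation of the phenoxide by the diaryliodonium salt should transfer one 2,4-dibromophenyl group to oxygen. This gives 14, where the route is rejoined, and the other aryl group leaves as the aryl iodide.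

Step 4. The ethynyl ether may decompose during quench, concentration or storage, through polymerisation or acid-catalysed hydration to the aryl acetate. The fallback avoids the free terminal alkyne and sets out from 7. The lithium acetylide 9 is generated as before and quenched with Me3SiCl to give {[2-(benzyloxy)-3-methoxyphenoxy]ethynyl}(trimethyl)silane F2, a storable silyl-capped ynol ether. F2 is heated with pyrone 12 in toluene. Both the steric demand of silicon and its stabilisation of positive charge on the oxygen-bearing carbon favour the same orientation. The cycloaddition should proceed through the silylated bridged lactone F3 (not isolated) to {2-[2-(benzyloxy)-3-methoxyphenoxy]-3,5-dibromophenyl}(trimethyl)silane F4. Protodesilylation of F4 with TBAF in wet THF at 60 °C removes the silyl group ortho to the ether oxygen. The route is rejoined at 14.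

Step 8. The bromination may stall before the third bromine enters the crowded ring A, or bromine may oxidise the free, electron-rich phenol in competition with substitution. The fallback reverses the order of the last two operations and sets out from 14. With the phenol still benzylated there is nothing to oxidise. Br2 in AcOH/CH2Cl2, with cat. FeBr3 if needed, should brominate the three ring A positions, each para to an oxygen, to give 2-(benzyloxy)-4,5,6-tribromo-1-(2,4-dibromophenoxy)-3-methoxybenzene F5. Cleavage of the benzyl ether of F5 with BCl3 and pentamethylbenzene in CH2Cl2 at −78 °C then gives the target. The ring is now electron-poor and not prone to C-benzylation. The route is rejoined at 16.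

**Further compounds**

F1 | step 6 | bis(2,4-dibromophenyl)iodonium chloride | [Cl-].Brc1ccc([I+]c2ccc(Br)cc2Br)c(Br)c1
F2 | step 4 | {[2-(benzyloxy)-3-methoxyphenoxy]ethynyl}(trimethyl)silane | COc1cccc(OC#C[Si](C)(C)C)c1OCc1ccccc1
F3 | step 4 | 5-[2-(benzyloxy)-3-methoxyphenoxy]-4,7-dibromo-6-(trimethylsilyl)-2-oxabicyclo[2.2.2]octa-5,7-dien-3-one (racemic, not isolated) | O=C1OC2C([Si](C)(C)C)=C(Oc3cccc(OC)c3OCc3ccccc3)C1(Br)C=C2Br
F4 | step 4 | {2-[2-(benzyloxy)-3-methoxyphenoxy]-3,5-dibromophenyl}(trimethyl)silane | COc1cccc(Oc2c(Br)cc(Br)cc2[Si](C)(C)C)c1OCc1ccccc1
F5 | step 8 | 2-(benzyloxy)-4,5,6-tribromo-1-(2,4-dibromophenoxy)-3-methoxybenzene | COc1c(OCc2ccccc2)c(Oc2ccc(Br)cc2Br)c(Br)c(Br)c1Br
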